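**Strategy.** Everything rests on reading the cyclopentenone ring (C8–C9–C10–C11–C12, prostanoid numbering), with its 1,4-related oxygens at C9 and C12 and the bromine at C10, as a rearranged 3-bromofuran. An enantioselective acid-catalysed Piancatelli rearrangement of a flat, achiral 3-bromo-5-octenylfurfuryl alcohol is the key step. It is a conrotatory 4π closure of a C8–C12 oxidopentadienyl cation that mirrors the presumed biosynthetic ring closure of the marine prostanoids. In one operation it creates the ring, the C8–C12 bond, the C12 tertiary carbinol stereocentre, the enone and the vinyl bromide. The dienylidene side chain is then attached with fixed 5E,7Z geometry by formylation, Z-selective enol triflation and Suzuki coupling.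

Key step: step 4

Remark on the chemistry: the sense of induction of the chiral acid cannot be assigned in advance, so the catalyst antipode that leads to (4S)-8 is assumed; C12 is labelled S in 8 and R from 10 onwards only because C8 becomes sp2, no bond at C12 being touched.

**Step 1**
Reactants: 1 (2Z)-oct-2-en-1-ol
Product: 2 (2Z)-1-bromooct-2-ene
Conditions: CBr4, PPh3, CH2Cl2, 0 °C
Reagents that add atoms: carbon tetrabromide, BrC(Br)(Br)Br
Why: Appel bromination replaces the primary allylic hydroxyl by SN2 attack of bromide on the alkoxyphosphonium ion under neutral conditions, so neither allylic transposition nor Z to E isomerisation is expected.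

**Step 2**
Reactants: 3 3-bromofuran-2-carboxylic acid; 2 (2Z)-1-bromooct-2-ene
Product: 5 3-bromo-5-[(2Z)-oct-2-en-1-yl]furan-2-carboxylic acid, via dilithio furoate 4 (not isolated)
Conditions: LiN(i-Pr)2 (2.2 equiv), THF, −78 °C; then 2, −78 → 0 °C; then dilute aq. HCl
Reagents that add atoms: none
Why: Metalation of a 2-furoic acid dianion: the lithium carboxylate is lithiated at the only free α-position (C5), and this C–Li bond is alkylated by the primary allylic bromide in a direct SN2 reaction while the carboxylate stays inert and the Z-alkene is untouched.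

**Step 3**
Reactants: 5 3-bromo-5-[(2Z)-oct-2-en-1-yl]furan-2-carboxylic acid
Product: 6 {3-bromo-5-[(2Z)-oct-2-en-1-yl]furan-2-yl}methanol
Conditions: LiAlH4, THF, 0 °C → rt; then H2O
Reagents that add atoms: none
Why: Hydride reduction of the carboxylic acid to the primary alcohol, under which the furyl bromide and the isolated alkene should not be reduced at or below room temperature.

**Step 4**
Reactants: 6 {3-bromo-5-[(2Z)-oct-2-en-1-yl]furan-2-yl}methanol
Product: 8 (4S)-2-bromo-4-hydroxy-4-[(2Z)-oct-2-en-1-yl]cyclopent-2-en-1-one, via ring-opened dienol 7 (not isolated)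
Conditions: chiral confined imidodiphosphorimidate (IDPi) Brønsted acid (5 mol %), H2O (5 equiv), CHCl3, 40 °C
Reagents that add atoms: water, O
Why: Proposed new method: the acid ionises the furfuryl alcohol to a 2-methylene-2H-furanium cation, water adds at the alkylated C5 (the future C12), the hemiketal opens to dienol 7, and its O-protonated form, a 3-bromo-1,4-dihydroxypentadienyl cation spanning C8–C12, closes the C8–C12 bond by a thermally allowed conrotatory 4π electrocyclisation before proton loss unveils the C9 ketone. The closest known reactions are the racemic Piancatelli rearrangement of 5-methyl-2-furylcarbinols (ZnCl2 or protic acid), the chiral phosphoric acid-catalysed asymmetric aza-Piancatelli rearrangement and IDPi-catalysed asymmetric Nazarov cyclisations; an enantioselective variant with water on a primary 5-alkylfurfuryl alcohol is not established. The cyclopentenone ring is closed in the Nazarov-type conrotatory 4π mode between the termini C8 and C12 of the pentadienyl cation. C12 is the only new stereocentre and follows from the sense of conrotation, which the confined chiral counter-anion, hydrogen-bonded to the two O–H groups of the cation, is expected to dictate. The step needs attack of water at C5 in place of oligomerisation and a single helical sense of the cation: both α-positions of the furan are substituted and C3 carries bromine, so only C5 is open to water and Friedel–Crafts self-condensation is suppressed, while the bromine on the central carbon of the cation ends up as the C10–Br of the enone.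

**Step 5**
Reactants: 8 (4S)-2-bromo-4-hydroxy-4-[(2Z)-oct-2-en-1-yl]cyclopent-2-en-1-one
Product: 10 (4R,5Z)-2-bromo-4-hydroxy-5-(hydroxymethylidene)-4-[(2Z)-oct-2-en-1-yl]cyclopent-2-en-1-one, via dilithium alkoxide enolate 9 (not isolated)
Conditions: LiN(SiMe3)2 (2.1 equiv), THF, −78 °C; then HCO2CH2CF3 (1.05 equiv), −78 °C; then dilute aq. HCl
Reagents that add atoms: 2,2,2-trifluoroethyl formate, O=COCC(F)(F)F
Why: Crossed Claisen C-formylation of the kinetic lithium enolate at C8 (the only enolisable position) by the activated formate, with the tertiary hydroxyl carried as a hindered lithium alkoxide that, as a β-oxido enolate, should neither eliminate nor open by retro-aldol at −78 °C; the product rests as the hydrogen-bonded Z-enol and C12 is not touched.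

**Step 6**
Reactants: 10 (4R,5Z)-2-bromo-4-hydroxy-5-(hydroxymethylidene)-4-[(2Z)-oct-2-en-1-yl]cyclopent-2-en-1-one
Product: 12 (Z)-[(5R)-3-bromo-5-hydroxy-5-[(2Z)-oct-2-en-1-yl]-2-oxocyclopent-3-en-1-ylidene]methyl trifluoromethanesulfonate, via lithium chelate enolate 11 (not isolated)
Conditions: LiN(SiMe3)2 (1.0 equiv), THF, −78 °C; then PhNTf2, −78 → 0 °C; then cold dilute aq. HCl
Reagents that add atoms: N-phenylbis(trifluoromethanesulfonimide), O=S(=O)(N(c1ccccc1)S(=O)(=O)C(F)(F)F)C(F)(F)F
Why: O-sulfonylation of a 1,3-dicarbonyl enolate: one equivalent of base removes only the acidic enol proton, lithium holds both oxygens in a U-shaped chelate, and triflation of the unhindered formyl oxygen should give the enol triflate with OTf cis to C9=O (the 7Z precursor), a geometry that the quaternary C12 on the other side also favours.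

**Step 7**
Reactants: 13 methyl hex-5-ynoate
Product: 14 methyl (5E)-6-(4,4,5,5-tetramethyl-1,3,2-dioxaborolan-2-yl)hex-5-enoate
Conditions: pinacolborane (1.1 equiv), Cp2Zr(H)Cl (5 mol %), Et3N (10 mol %), neat, 60 °C
Reagents that add atoms: pinacolborane, CC1(C)OBOC1(C)C
Why: Zirconium-catalysed hydroboration of a terminal alkyne, a syn anti-Markovnikov addition of H–B that fixes the E geometry of the later C5=C6 bond and tolerates the ester.

**Step 8**
Reactants: 12 (Z)-[(5R)-3-bromo-5-hydroxy-5-[(2Z)-oct-2-en-1-yl]-2-oxocyclopent-3-en-1-ylidene]methyl trifluoromethanesulfonate; 14 methyl (5E)-6-(4,4,5,5-tetramethyl-1,3,2-dioxaborolan-2-yl)hex-5-enoate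
Product: 15 methyl (5E,7Z)-7-[(5R)-3-bromo-5-hydroxy-5-[(2Z)-oct-2-en-1-yl]-2-oxocyclopent-3-en-1-ylidene]hept-5-enoate
Conditions: Pd(PPh3)4 (5 mol %), K3PO4 (2 equiv), THF–H2O, 25 °C, exclusion of light
Reagents that add atoms: none
Why: Suzuki–Miyaura coupling forms the C6–C7 bond with retention at both sp2 carbons and so delivers the 5E,7Z-dienylidene directly; oxidative addition of zerovalent palladium to the β-triflyloxy enone is expected to be much faster than to the C10–Br bond of the α-bromo enone, so the vinyl bromide should survive at room temperature.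

**Compound list**
1 | (2Z)-oct-2-en-1-ol | CCCCC/C=C\CO | starting material
2 | (2Z)-1-bromooct-2-ene | CCCCC/C=C\CBr | intermediate
3 | 3-bromofuran-2-carboxylic acid | OC(=O)c1occc1Br | starting material
4 | lithium 3-bromo-5-lithiofuran-2-carboxylate (dilithio furoate) | [Li]c1cc(Br)c(C(=O)O[Li])o1 | intermediate (not isolated)
5 | 3-bromo-5-[(2Z)-oct-2-en-1-yl]furan-2-carboxylic acid | CCCCC/C=C\Cc1cc(Br)c(C(=O)O)o1 | intermediate
6 | {3-bromo-5-[(2Z)-oct-2-en-1-yl]furan-2-yl}methanol | CCCCC/C=C\Cc1cc(Br)c(CO)o1 | intermediate
7 | (3E,7Z)-3-bromo-2-hydroxytrideca-1,3,7-trien-5-one (ring-opened dienol, reacts as its O-protonated cation) | C=C(O)/C(Br)=C\C(=O)C/C=C\CCCCC | intermediate (not isolated)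
8 | (4S)-2-bromo-4-hydroxy-4-[(2Z)-oct-2-en-1-yl]cyclopent-2-en-1-one | CCCCC/C=C\C[C@@]1(O)C=C(Br)C(=O)C1 | intermediate
9 | dilithium alkoxide enolate of 8 | CCCCC/C=C\C[C@@]1(O[Li])C=C(Br)C(O[Li])=C1 | intermediate (not isolated)
10 | (4R,5Z)-2-bromo-4-hydroxy-5-(hydroxymethylidene)-4-[(2Z)-oct-2-en-1-yl]cyclopent-2-en-1-one | CCCCC/C=C\C[C@@]1(O)C=C(Br)C(=O)/C1=C\O | intermediate
11 | lithium chelate enolate of 10 | CCCCC/C=C\C[C@@]1(O)C=C(Br)C(=O)/C1=C\O[Li] | intermediate (not isolated)
12 | (Z)-[(5R)-3-bromo-5-hydroxy-5-[(2Z)-oct-2-en-1-yl]-2-oxocyclopent-3-en-1-ylidene]methyl trifluoromethanesulfonate | CCCCC/C=C\C[C@@]1(O)C=C(Br)C(=O)/C1=C\OS(=O)(=O)C(F)(F)F | intermediate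
13 | methyl hex-5-ynoate | COC(=O)CCCC#C | starting material
14 | methyl (5E)-6-(4,4,5,5-tetramethyl-1,3,2-dioxaborolan-2-yl)hex-5-enoate | COC(=O)CCC/C=C/B1OC(C)(C)C(C)(C)O1 | intermediate
15 | methyl (5E,7Z)-7-[(5R)-3-bromo-5-hydroxy-5-[(2Z)-oct-2-en-1-yl]-2-oxocyclopent-3-en-1-ylidene]hept-5-enoate | CCCCC/C=C\C[C@@]1(O)C=C(Br)C(=O)/C1=C\C=C\CCCC(=O)OC | target

**Step count and risks**
Total step count: 8. Longest linear sequence: 7 steps (1 → 2 → 5 → 6 → 8 → 10 → 12 → 15).

Steps most likely to fail:

1. Step 4 (Proposed new method). Ionisation of the primary, bromine-deactivated furfuryl alcohol by the chiral acid may be too slow to compete with decomposition, or the conrotatory closure may proceed with poor enantiofacial control. Fallback with known chemistry: starting from 6, heating with ZnCl2 in dioxane–water (the established racemic Piancatelli conditions for 5-alkyl-2-furylcarbinols) should lead, through the same dienol 7, to the racemic bromoenone F1. Preparative chromatography on a chiral stationary phase then separates 8 from its (4R)-enantiomer F2, and the route is rejoined at 8.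

2. Step 8. Oxidative addition into the C10–Br bond may compete with the triflate, the vinylogous acyl triflate may be hydrolysed by the aqueous base, or the 7Z geometry may erode at the vinylpalladium stage. Fallback: starting from 8, the dilithium species 9 is generated as in step 5 and added to methyl (5E)-7-oxohept-5-enoate F3 (from methyl 5-oxopentanoate and (triphenylphosphoranylidene)acetaldehyde by Wittig olefination) to give the aldol adducts F4. Selective mesylation of the secondary allylic hydroxyl (MsCl, Et3N) gives the mesylate F5, and E1cB elimination with DBU should give 15 together with its 7E isomer F6. Chromatography separates 15, F6 is returned to the mixture of isomers by photochemical equilibration, and the route is rejoined at 15.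

3. Step 5. The unprotected tertiary alkoxide may be O-formylated, or the ring may open by retro-aldol cleavage once the formyl group has made C8 a stabilised leaving carbanion. Fallback: starting from 8, silylation with Et3SiOTf and 2,6-lutidine gives the triethylsilyl ether F7. Its lithium enolate F8 (LiN(SiMe3)2, THF, −78 °C) is formylated with HCO2CH2CF3 to the silylated hydroxymethylidene ketone F9, and HF·pyridine removes the silyl group to give 10, where the route is rejoined.

**Further compounds**
F1 | step 4 | rac-2-bromo-4-hydroxy-4-[(2Z)-oct-2-en-1-yl]cyclopent-2-en-1-one | CCCCC/C=C\CC1(O)C=C(Br)C(=O)C1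
F2 | step 4 | (4R)-2-bromo-4-hydroxy-4-[(2Z)-oct-2-en-1-yl]cyclopent-2-en-1-one | CCCCC/C=C\C[C@]1(O)C=C(Br)C(=O)C1
F3 | step 8 | methyl (5E)-7-oxohept-5-enoate | COC(=O)CCC/C=C/C=O
F4 | step 8 | methyl (5E)-7-hydroxy-7-[3-bromo-5-hydroxy-5-[(2Z)-oct-2-en-1-yl]-2-oxocyclopent-3-en-1-yl]hept-5-enoate, aldol adducts of 8 (C7 and C8 epimers, C12 as in 8) | CCCCC/C=C\C[C@@]1(O)C=C(Br)C(=O)C1C(O)/C=C/CCCC(=O)OC
F5 | step 8 | 7-O-methanesulfonate of F4 | CCCCC/C=C\C[C@@]1(O)C=C(Br)C(=O)C1C(OS(C)(=O)=O)/C=C/CCCC(=O)OC
F6 | step 8 | methyl (5E,7E)-7-[(5R)-3-bromo-5-hydroxy-5-[(2Z)-oct-2-en-1-yl]-2-oxocyclopent-3-en-1-ylidene]hept-5-enoate (7E isomer of 15) | CCCCC/C=C\C[C@@]1(O)C=C(Br)C(=O)/C1=C/C=C/CCCC(=O)OC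
F7 | step 5 | (4S)-2-bromo-4-[(2Z)-oct-2-en-1-yl]-4-(triethylsilyloxy)cyclopent-2-en-1-one | CCCCC/C=C\C[C@@]1(O[Si](CC)(CC)CC)C=C(Br)C(=O)C1
F8 | step 5 | lithium enolate of F7 | CCCCC/C=C\C[C@@]1(O[Si](CC)(CC)CC)C=C(Br)C(O[Li])=C1
F9 | step 5 | (4R,5Z)-2-bromo-5-(hydroxymethylidene)-4-[(2Z)-oct-2-en-1-yl]-4-(triethylsilyloxy)cyclopent-2-en-1-one | CCCCC/C=C\C[C@@]1(O[Si](CC)(CC)CC)C=C(Br)C(=O)/C1=C\O
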